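**Strategy.** The route rests on cutting ring B (the dihydrofuran) of the target at two bonds, C3–C3a and O1–C7a, so that O1, C2 and C3 come from a terminal epoxide and C3a/C7a from an ortho C–H/ipso C–I pair of an aryl iodide. One Pd/norbornene (Catellani) operation joins both bonds and transfers the epoxide stereocentre unchanged to C2. The precursors are methyl 2-iodo-4,6-bis(methoxymethoxy)benzoate, whose ester blocks the second ortho position and later becomes the methylene bridge, and an enantiopure silyl-protected epoxy alcohol from a Sharpless kinetic resolution. The phenols are carried as MOM ethers so that the last deprotection is mild; the C5 acetyl group and the pyranone are added afterwards.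

Key step: step 9

Assumption: CIP analysis of the target gives (R) at C2, and since the key step breaks no bond at the epoxide methine the (2R)-oxirane is required, which is the epoxide L-(+)-tartrate forms from the fast-reacting (S)-allylic alcohol; MOM (phenols) and TBDPS (carbinol) are protecting-group choices that leave the two key-step partners and the bonds formed unchanged in skeleton.

**Step 1**
Reactants: 1 1-iodo-3,5-dimethoxybenzene
Product: 3 2-iodo-4,6-dimethoxybenzaldehyde, via iminium chloride 2 (not isolated)
Conditions: POCl3, DMF, 0 to 80 °C; then H2O, 50 °C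
Reagents that add atoms: N,N-dimethylformamide CN(C)C=O; water O
Why: Vilsmeier–Haack formylation, in which the chloroiminium electrophile attacks the ring carbon that is para to one methoxy group and ortho to the other (less encumbered than the carbon between the two methoxy groups) and hydrolysis of iminium salt 2 releases the aldehyde.

**Step 2**
Reactants: 3 2-iodo-4,6-dimethoxybenzaldehyde
Product: 4 2,4-dihydroxy-6-iodobenzaldehyde
Conditions: BBr3, CH2Cl2, −78 °C to rt; then H2O
Reagents that add atoms: none
Why: Lewis-acid cleavage of both aryl methyl ethers is done here, where only an aryl iodide and an aldehyde are present, so that the phenols can be re-protected in a form removable at the end by dilute acid.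

**Step 3**
Reactants: 4 2,4-dihydroxy-6-iodobenzaldehyde
Product: 5 2-iodo-4,6-bis(methoxymethoxy)benzaldehyde
Conditions: NaH, MOMCl, THF–DMF, 0 °C to rt
Reagents that add atoms: chloromethyl methyl ether COCCl
Why: Williamson-type O-alkylation of both phenoxides gives acetal ethers that are inert to carbonate base, hydride and organolithium reagents, later direct lithiation to C5, and come off in mild acid.

**Step 4**
Reactants: 5 2-iodo-4,6-bis(methoxymethoxy)benzaldehyde
Product: 6 2-iodo-4,6-bis(methoxymethoxy)benzoic acid
Conditions: NaClO2, NaH2PO4, 2-methyl-2-butene, t-BuOH–H2O, rt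
Reagents that add atoms: sodium chlorite [Na+].[O-]Cl=O
Why: Pinnick oxidation converts the non-enolisable aldehyde into the acid at about pH 4, where MOM ethers are stable, while 2-methyl-2-butene traps the hypochlorous acid that could chlorinate the electron-rich ring.

**Step 5**
Reactants: 6 2-iodo-4,6-bis(methoxymethoxy)benzoic acid
Product: 7 methyl 2-iodo-4,6-bis(methoxymethoxy)benzoate
Conditions: MeI, K2CO3, DMF, rt
Reagents that add atoms: iodomethane CI
Why: SN2 O-methylation of the carboxylate avoids the acid of a Fischer esterification (which would strip the MOM groups) and is insensitive to the two ortho substituents.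

**Step 6**
Reactants: 8 5-bromo-2-methylpent-2-ene; 9 acrolein
Product: 11 (3RS)-7-methylocta-1,6-dien-3-ol, via homoprenylmagnesium bromide 10 (not isolated)
Conditions: Mg, THF, rt; then 9, −78 to 0 °C; then H2O
Reagents that add atoms: none
Why: Grignard formation and 1,2-addition to the enal at low temperature give the racemic secondary allylic alcohol needed for the resolution.

**Step 7**
Reactants: 11 (3RS)-7-methylocta-1,6-dien-3-ol
Product: 12 (1S)-5-methyl-1-[(2R)-oxiran-2-yl]hex-4-en-1-ol
Conditions: Ti(OiPr)4 (10 mol %), L-(+)-DIPT (15 mol %), TBHP (0.45 equiv), 4 Å MS, CH2Cl2, −20 °C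
Reagents that add atoms: tert-butyl hydroperoxide CC(C)(C)OO
Why: Sharpless kinetic resolution, in which the titanium–L-(+)-tartrate catalyst epoxidises the (S)-alcohol much faster than the (R)-alcohol and on the face that gives the erythro (1S,2R) epoxy alcohol, the remote trisubstituted alkene lacking a directing hydroxyl staying untouched and conversion held below one half to keep the product enantiomerically enriched.

**Step 8**
Reactants: 12 (1S)-5-methyl-1-[(2R)-oxiran-2-yl]hex-4-en-1-ol
Product: 13 tert-butyl{[(1S)-5-methyl-1-[(2R)-oxiran-2-yl]hex-4-en-1-yl]oxy}diphenylsilane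
Conditions: TBDPSCl, imidazole, DMF, rt
Reagents that add atoms: tert-butyl(chloro)diphenylsilane CC(C)(C)[Si](Cl)(c1ccccc1)c1ccccc1
Why: Silylation masks the carbinol for the palladium step, the bulky TBDPS group being chosen because it resists 1,2-migration to the neighbouring alkoxide that appears when the epoxide is opened.

**Step 9**
Reactants: 7 methyl 2-iodo-4,6-bis(methoxymethoxy)benzoate; 13 tert-butyl{[(1S)-5-methyl-1-[(2R)-oxiran-2-yl]hex-4-en-1-yl]oxy}diphenylsilane
Product: 14 methyl (2R)-2-[(1S)-1-{[tert-butyl(diphenyl)silyl]oxy}-5-methylhex-4-en-1-yl]-4,6-bis(methoxymethoxy)-2,3-dihydro-1-benzofuran-7-carboxylate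
Conditions: Pd(OAc)2 (10 mol %), XPhos (20 mol %), potassium 5-norbornene-2-carboxylate (50 mol %), K2CO3 (2 equiv), 13 (1.5 equiv), NMP, 80 °C
Reagents that add atoms: none
Why: Zerovalent palladium inserts into the C–I bond of 7, norbornene carbopalladation and palladation of the only free ortho C–H (future C3a) give an aryl–norbornyl palladacycle of divalent palladium, which opens epoxide 13 at its CH2 carbon to a tetravalent palladium alkoxide; C–C reductive elimination forms C3–C3a and the now doubly ortho-substituted aryl palladium expels norbornene. Ring B is then closed by C–O reductive elimination from the six-membered aryl palladium alkoxide chelate at the ipso carbon (O1–C7a), that is, an intramolecular aryl etherification in the 5-exo sense. The closest known reaction type is the Catellani-type Pd/norbornene annulation of ortho-substituted aryl iodides with terminal epoxides to 2,3-dihydrobenzofurans. No stereocentre is created: the C–O bond at the epoxide methine stays intact, so its (R) configuration is carried over as (2R) and the (1S) carbinol is a spectator. The step needs site selectivity on the arene, secured by the C7 ester that leaves a single ortho C–H and triggers norbornene extrusion after one alkylation (C5–H is meta and inert), and regioselective opening at the unhindered epoxide CH2. Chemoselectivity is secured by keeping the future alkene as a silyl ether rather than a vinyl epoxide that zerovalent palladium would ionise, by a TBDPS group too bulky to migrate to the new alkoxide, and by MOM ethers and a hindered ester that ignore carbonate base.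

**Step 10**
Reactants: 14 methyl (2R)-2-[(1S)-1-{[tert-butyl(diphenyl)silyl]oxy}-5-methylhex-4-en-1-yl]-4,6-bis(methoxymethoxy)-2,3-dihydro-1-benzofuran-7-carboxylate
Product: 15 methyl (2R)-2-[(1S)-1-hydroxy-5-methylhex-4-en-1-yl]-4,6-bis(methoxymethoxy)-2,3-dihydro-1-benzofuran-7-carboxylate
Conditions: TBAF, AcOH (1:1), THF, rt
Reagents that add atoms: none
Why: Fluoride-induced Si–O cleavage, buffered with acetic acid so that the liberated alkoxide does not attack the C7 ester, frees the secondary alcohol.

**Step 11**
Reactants: 15 methyl (2R)-2-[(1S)-1-hydroxy-5-methylhex-4-en-1-yl]-4,6-bis(methoxymethoxy)-2,3-dihydro-1-benzofuran-7-carboxylate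
Product: 16 methyl (2R)-4,6-bis(methoxymethoxy)-2-(5-methylhex-4-enoyl)-2,3-dihydro-1-benzofuran-7-carboxylate
Conditions: DMP, CH2Cl2, rt
Reagents that add atoms: none
Why: Dess–Martin oxidation works under neutral to weakly acidic conditions, so the alpha-aryloxy ketone is formed without exposing the now enolisable C2 stereocentre to base.

**Step 12**
Reactants: 16 methyl (2R)-4,6-bis(methoxymethoxy)-2-(5-methylhex-4-enoyl)-2,3-dihydro-1-benzofuran-7-carboxylate
Product: 17 methyl (2R)-4,6-bis(methoxymethoxy)-2-(6-methylhepta-1,5-dien-2-yl)-2,3-dihydro-1-benzofuran-7-carboxylate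
Conditions: Zn, CH2Br2, TiCl4, THF (reagent pre-formed at 5 °C); then 16, CH2Cl2, 0 °C to rt
Reagents that add atoms: dibromomethane BrCBr
Why: Takai–Lombardo methylenation is non-basic, so C2 is not epimerised, and it attacks ketones but not esters, so the side-chain 1,1-disubstituted alkene is formed while the C7 ester survives.

**Step 13**
Reactants: 17 methyl (2R)-4,6-bis(methoxymethoxy)-2-(6-methylhepta-1,5-dien-2-yl)-2,3-dihydro-1-benzofuran-7-carboxylate
Product: 18 [(2R)-4,6-bis(methoxymethoxy)-2-(6-methylhepta-1,5-dien-2-yl)-2,3-dihydro-1-benzofuran-7-yl]methanol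
Conditions: LiAlH4, THF, 0 °C; then H2O
Reagents that add atoms: none
Why: Hydride reduction of the hindered benzoate to the benzylic alcohol removes the only group that would not survive the lithiation and prepares the later oxidation to the aldehyde.

**Step 14**
Reactants: 18 [(2R)-4,6-bis(methoxymethoxy)-2-(6-methylhepta-1,5-dien-2-yl)-2,3-dihydro-1-benzofuran-7-yl]methanol
Product: 20 1-[(2R)-7-(hydroxymethyl)-4,6-bis(methoxymethoxy)-2-(6-methylhepta-1,5-dien-2-yl)-2,3-dihydro-1-benzofuran-5-yl]ethan-1-one, via dilithiated alkoxide 19 (not isolated)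
Conditions: n-BuLi (2.2 equiv), THF, −20 to 0 °C; then MeC(O)N(OMe)Me, −78 °C to rt; then H2O
Reagents that add atoms: N-methoxy-N-methylacetamide CC(=O)N(C)OC
Why: Directed ortho-metalation, in which the first equivalent of n-BuLi forms the benzylic alkoxide and the second removes the only aromatic hydrogen, C5–H, flanked by two coordinating OMOM groups, after which the aryllithium acylates the Weinreb amide, whose chelated adduct gives the methyl ketone only on work-up.

**Step 15**
Reactants: 20 1-[(2R)-7-(hydroxymethyl)-4,6-bis(methoxymethoxy)-2-(6-methylhepta-1,5-dien-2-yl)-2,3-dihydro-1-benzofuran-5-yl]ethan-1-one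
Product: 21 (2R)-5-acetyl-4,6-bis(methoxymethoxy)-2-(6-methylhepta-1,5-dien-2-yl)-2,3-dihydro-1-benzofuran-7-carbaldehyde
Conditions: MnO2, CH2Cl2, rt
Reagents that add atoms: none
Why: MnO2 oxidises only the electron-rich benzylic alcohol, stops at the aldehyde, and leaves the ketone and both alkenes alone.

**Step 16**
Reactants: 22 methyl 3-oxopentanoate
Product: 24 methyl 4-methyl-3,5-dioxoheptanoate, via keto ester dianion 23 (not isolated)
Conditions: NaH, then n-BuLi, THF, 0 °C; then EtC(O)N(OMe)Me, −78 to 0 °C; then aq. HCl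
Reagents that add atoms: N-methoxy-N-methylpropanamide CCC(=O)N(C)OC
Why: Gamma-acylation of a beta-keto ester dianion, in which the more reactive gamma-carbanion attacks the Weinreb amide and the stable tetrahedral adduct prevents a second addition, gives the 3,5-diketo ester.

**Step 17**
Reactants: 24 methyl 4-methyl-3,5-dioxoheptanoate
Product: 25 6-ethyl-4-hydroxy-5-methyl-2H-pyran-2-one
Conditions: DBU, toluene, 110 °C; then aq. HCl
Reagents that add atoms: none
Why: Base-promoted lactonisation of the enolised 3,5-diketo ester (C5 enol oxygen onto the ester carbonyl with loss of methanol) is the standard closure of triketide esters to 4-hydroxy-2-pyranones and places ethyl at C6 and methyl at C5.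

**Step 18**
Reactants: 21 (2R)-5-acetyl-4,6-bis(methoxymethoxy)-2-(6-methylhepta-1,5-dien-2-yl)-2,3-dihydro-1-benzofuran-7-carbaldehyde; 25 6-ethyl-4-hydroxy-5-methyl-2H-pyran-2-one
Product: 27 3-{[(2R)-5-acetyl-4,6-bis(methoxymethoxy)-2-(6-methylhepta-1,5-dien-2-yl)-2,3-dihydro-1-benzofuran-7-yl]methyl}-6-ethyl-4-hydroxy-5-methyl-2H-pyran-2-one, via alkylidene pyrandione 26 (not isolated)
Conditions: L-proline (20 mol %), Hantzsch ester (1.2 equiv), EtOH–CH2Cl2, rt to 40 °C
Reagents that add atoms: none
Why: Organocatalytic reductive Knoevenagel alkylation, in which proline catalyses condensation of the aldehyde with the nucleophilic C3 of the 4-hydroxypyranone and the electron-poor alkylidene 26 is reduced at once by hydride transfer from the Hantzsch ester before a second pyranone can add, leaves the methylene bridge while the hindered ketone does not react.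

**Step 19**
Reactants: 27 3-{[(2R)-5-acetyl-4,6-bis(methoxymethoxy)-2-(6-methylhepta-1,5-dien-2-yl)-2,3-dihydro-1-benzofuran-7-yl]methyl}-6-ethyl-4-hydroxy-5-methyl-2H-pyran-2-one
Product: 28 3-{[(2R)-5-acetyl-4,6-dihydroxy-2-(6-methylhepta-1,5-dien-2-yl)-2,3-dihydro-1-benzofuran-7-yl]methyl}-6-ethyl-4-hydroxy-5-methyl-2H-pyran-2-one
Conditions: HCl (3 M aq.), MeOH, rt
Reagents that add atoms: none
Why: Acid-catalysed acetal exchange with methanol removes both MOM groups, which are activated by the flanking acetyl carbonyl, under conditions too mild to protonate the alkenes or ionise the allylic aryl ether at C2.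

**Compound list**
1 | 1-iodo-3,5-dimethoxybenzene | COc1cc(I)cc(OC)c1 | starting material
2 | N-[(2-iodo-4,6-dimethoxyphenyl)methylidene]-N-methylmethanaminium chloride | COc1cc(I)c(C=[N+](C)C)c(OC)c1.[Cl-] | intermediate
3 | 2-iodo-4,6-dimethoxybenzaldehyde | COc1cc(I)c(C=O)c(OC)c1 | intermediate
4 | 2,4-dihydroxy-6-iodobenzaldehyde | O=Cc1c(O)cc(O)cc1I | intermediate
5 | 2-iodo-4,6-bis(methoxymethoxy)benzaldehyde | COCOc1cc(I)c(C=O)c(OCOC)c1 | intermediate
6 | 2-iodo-4,6-bis(methoxymethoxy)benzoic acid | COCOc1cc(I)c(C(=O)O)c(OCOC)c1 | intermediate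
7 | methyl 2-iodo-4,6-bis(methoxymethoxy)benzoate | COCOc1cc(I)c(C(=O)OC)c(OCOC)c1 | intermediate
8 | 5-bromo-2-methylpent-2-ene | CC(C)=CCCBr | starting material
9 | acrolein (prop-2-enal) | C=CC=O | starting material
10 | (4-methylpent-3-en-1-yl)magnesium bromide | CC(C)=CCC[Mg]Br | intermediate
11 | (3RS)-7-methylocta-1,6-dien-3-ol (racemic) | C=CC(O)CCC=C(C)C | intermediate
12 | (1S)-5-methyl-1-[(2R)-oxiran-2-yl]hex-4-en-1-ol | CC(C)=CCC[C@H](O)[C@H]1CO1 | intermediate
13 | tert-butyl{[(1S)-5-methyl-1-[(2R)-oxiran-2-yl]hex-4-en-1-yl]oxy}diphenylsilane | CC(C)=CCC[C@H](O[Si](c1ccccc1)(c1ccccc1)C(C)(C)C)[C@H]1CO1 | intermediate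
14 | methyl (2R)-2-[(1S)-1-{[tert-butyl(diphenyl)silyl]oxy}-5-methylhex-4-en-1-yl]-4,6-bis(methoxymethoxy)-2,3-dihydro-1-benzofuran-7-carboxylate | CC(C)=CCC[C@H](O[Si](c1ccccc1)(c1ccccc1)C(C)(C)C)[C@H]1Cc2c(OCOC)cc(OCOC)c(C(=O)OC)c2O1 | intermediate
15 | methyl (2R)-2-[(1S)-1-hydroxy-5-methylhex-4-en-1-yl]-4,6-bis(methoxymethoxy)-2,3-dihydro-1-benzofuran-7-carboxylate | CC(C)=CCC[C@H](O)[C@H]1Cc2c(OCOC)cc(OCOC)c(C(=O)OC)c2O1 | intermediate
16 | methyl (2R)-4,6-bis(methoxymethoxy)-2-(5-methylhex-4-enoyl)-2,3-dihydro-1-benzofuran-7-carboxylate | CC(C)=CCCC(=O)[C@H]1Cc2c(OCOC)cc(OCOC)c(C(=O)OC)c2O1 | intermediate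
17 | methyl (2R)-4,6-bis(methoxymethoxy)-2-(6-methylhepta-1,5-dien-2-yl)-2,3-dihydro-1-benzofuran-7-carboxylate | C=C(CCC=C(C)C)[C@H]1Cc2c(OCOC)cc(OCOC)c(C(=O)OC)c2O1 | intermediate
18 | [(2R)-4,6-bis(methoxymethoxy)-2-(6-methylhepta-1,5-dien-2-yl)-2,3-dihydro-1-benzofuran-7-yl]methanol | C=C(CCC=C(C)C)[C@H]1Cc2c(OCOC)cc(OCOC)c(CO)c2O1 | intermediate
19 | lithium [(2R)-5-lithio-4,6-bis(methoxymethoxy)-2-(6-methylhepta-1,5-dien-2-yl)-2,3-dihydro-1-benzofuran-7-yl]methanolate | C=C(CCC=C(C)C)[C@H]1Cc2c(OCOC)c([Li])c(OCOC)c(CO[Li])c2O1 | intermediate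
20 | 1-[(2R)-7-(hydroxymethyl)-4,6-bis(methoxymethoxy)-2-(6-methylhepta-1,5-dien-2-yl)-2,3-dihydro-1-benzofuran-5-yl]ethan-1-one | C=C(CCC=C(C)C)[C@H]1Cc2c(OCOC)c(C(C)=O)c(OCOC)c(CO)c2O1 | intermediate
21 | (2R)-5-acetyl-4,6-bis(methoxymethoxy)-2-(6-methylhepta-1,5-dien-2-yl)-2,3-dihydro-1-benzofuran-7-carbaldehyde | C=C(CCC=C(C)C)[C@H]1Cc2c(OCOC)c(C(C)=O)c(OCOC)c(C=O)c2O1 | intermediate
22 | methyl 3-oxopentanoate | CCC(=O)CC(=O)OC | starting material
23 | sodium lithium dianion of methyl 3-oxopentanoate | [Li+].[Na+].C[CH-]C(=O)[CH-]C(=O)OC | intermediate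
24 | methyl 4-methyl-3,5-dioxoheptanoate | CCC(=O)C(C)C(=O)CC(=O)OC | intermediate
25 | 6-ethyl-4-hydroxy-5-methyl-2H-pyran-2-one | CCc1oc(=O)cc(O)c1C | intermediate
26 | 3-{[(2R)-5-acetyl-4,6-bis(methoxymethoxy)-2-(6-methylhepta-1,5-dien-2-yl)-2,3-dihydro-1-benzofuran-7-yl]methylidene}-6-ethyl-5-methyl-2H-pyran-2,4(3H)-dione | C=C(CCC=C(C)C)[C@H]1Cc2c(OCOC)c(C(C)=O)c(OCOC)c(C=C3C(=O)OC(CC)=C(C)C3=O)c2O1 | intermediate
27 | 3-{[(2R)-5-acetyl-4,6-bis(methoxymethoxy)-2-(6-methylhepta-1,5-dien-2-yl)-2,3-dihydro-1-benzofuran-7-yl]methyl}-6-ethyl-4-hydroxy-5-methyl-2H-pyran-2-one | C=C(CCC=C(C)C)[C@H]1Cc2c(OCOC)c(C(C)=O)c(OCOC)c(Cc3c(O)c(C)c(CC)oc3=O)c2O1 | intermediate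
28 | 3-{[(2R)-5-acetyl-4,6-dihydroxy-2-(6-methylhepta-1,5-dien-2-yl)-2,3-dihydro-1-benzofuran-7-yl]methyl}-6-ethyl-4-hydroxy-5-methyl-2H-pyran-2-one | C=C(CCC=C(C)C)[C@H]1Cc2c(O)c(C(C)=O)c(O)c(Cc3c(O)c(C)c(CC)oc3=O)c2O1 | target

**Step count.** Total: 19 steps. Longest linear sequence: 14 steps (steps 1–5, 9–15, 18, 19); the epoxide (steps 6–8) and the pyranone (steps 16–17) are side branches.

**Steps most likely to fail**

Step 9. Palladation of the C–H flanked by iodine and an OMOM group may be slow, so that the aryl palladium is reduced or couples with norbornene before the epoxide is taken up; the silyl group may also migrate within the ring-opened alkoxide and lead to a six-membered ether. Fallback: give up the epoxide and close ring B by an enantioselective Larock-type heteroannulation (Heck addition then allylic etherification) of an ortho-iodophenol with a 1,3-diene. Aryl iodide 7 would be hydroxylated (Pd2(dba)3, tBuXPhos, KOH, dioxane–water) to methyl 2-hydroxy-4,6-bis(methoxymethoxy)benzoate F1, and this iodinated ortho to the free hydroxyl (NIS, cat. iPr2NH, CH2Cl2) to methyl 2-hydroxy-3-iodo-4,6-bis(methoxymethoxy)benzoate F2. F2 and myrcene (7-methyl-3-methylideneocta-1,6-diene) with Pd2(dba)3, a chiral sulfinamide–phosphine ligand and K2CO3 should give, by aryl addition to the unsubstituted vinyl terminus and phenoxide attack on the internal carbon of the allyl palladium intermediate, the 2-alkenyl dihydrobenzofuran 17 directly, the ligand enantiomer being selected for (2R). The fallback sets out from 7, rejoins the route at 17, and makes steps 6–12 unnecessary.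

Step 14. Excess n-BuLi may deprotonate the benzylic C3 or allylic C2 position and open ring B, or the hindered aryllithium may take a proton from the amide so that 18 is returned. Fallback: replace deprotonation by electrophilic bromination and halogen–lithium exchange. Alcohol 18 would be brominated at C5, its most nucleophilic carbon (NBS, MeCN, −20 °C), to [(2R)-5-bromo-4,6-bis(methoxymethoxy)-2-(6-methylhepta-1,5-dien-2-yl)-2,3-dihydro-1-benzofuran-7-yl]methanol F3. n-BuLi (1 equiv) and then t-BuLi (2 equiv) at −78 °C exchange bromine for lithium faster than any C–H is removed, and acetaldehyde gives 1-[(2R)-7-(hydroxymethyl)-4,6-bis(methoxymethoxy)-2-(6-methylhepta-1,5-dien-2-yl)-2,3-dihydro-1-benzofuran-5-yl]ethan-1-ol F4 as a mixture of carbinol epimers, which does not matter. DMP then oxidises both alcohols at once to keto aldehyde 21. The fallback sets out from 18 and rejoins the route at 21, so step 15 is skipped.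

Step 18. The aldehyde carbon, flanked by the C6 OMOM group and O1, may condense too slowly with the pyranone, or the alkylidene intermediate may be intercepted by a second pyranone before hydride transfer. Fallback: make the same C–C bond from the benzylic alcohol instead of the aldehyde. Alcohol 20, whose benzylic position is stabilised by O1 and the C6 oxygen, would be ionised with a catalytic Lewis acid (Sc(OTf)3, 5 mol %, MeCN, 0 °C) in the presence of pyranone 25, which captures the benzylic cation at C3 (dehydrative Friedel–Crafts-type benzylation of a 4-hydroxypyranone). The fallback sets out from 20 and 25 and rejoins the route at 27, omitting step 15 and forming no new compound.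

**Further compounds**
F1 | step 9 | methyl 2-hydroxy-4,6-bis(methoxymethoxy)benzoate | COC(=O)c1c(O)cc(OCOC)cc1OCOC
F2 | step 9 | methyl 2-hydroxy-3-iodo-4,6-bis(methoxymethoxy)benzoate | COC(=O)c1c(O)c(I)c(OCOC)cc1OCOC
F3 | step 14 | [(2R)-5-bromo-4,6-bis(methoxymethoxy)-2-(6-methylhepta-1,5-dien-2-yl)-2,3-dihydro-1-benzofuran-7-yl]methanol | C=C(CCC=C(C)C)[C@H]1Cc2c(OCOC)c(Br)c(OCOC)c(CO)c2O1
F4 | step 14 | 1-[(2R)-7-(hydroxymethyl)-4,6-bis(methoxymethoxy)-2-(6-methylhepta-1,5-dien-2-yl)-2,3-dihydro-1-benzofuran-5-yl]ethan-1-ol | C=C(CCC=C(C)C)[C@H]1Cc2c(OCOC)c(C(C)O)c(OCOC)c(CO)c2O1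
F0 | step 18 | none | none
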